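**Retrosynthetic overview**

1. The target, read as (2S,6R,2'R,6'S), comes from methyl ester 38 (CH2OH ⇐ CO2CH3), which is cut by two Wittig disconnections at C11'=C12' and C11=C12 into ring B salt 18, C10 trienedial 34 and ring A salt 33.
2. Each salt comes from a ring C7 aldehyde (HWE, vinyl Grignard, PPh3·HBr), this from a cyclized acetate, this from an acyclic tertiary carbinol; C2'/C2 are set by SN2 opening of (R)-6,7-epoxyneryl/geranyl acetate with LiCH2CN, and the side chains by Wittig reaction on the derived lactol (a temporary ring).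
3. Key disconnection: C1'–C6' of ring B, a biomimetic cation–olefin closure of carbinol 10; the hydroxyprenyl chain is carried as its methyl enoate so that it stays out of the cation chemistry.
4. Enabling feature: in ring B the quaternary gem-dimethyl C1' (a tertiary cation once its oxygen leaves) stands 1,5 to C5', and the C4'=C5'(CH3)–C6'H unit is what a C5'=C6' olefin leaves after attack through C6' and proton loss from C4'; the Z olefin gives 2',6'-trans, the E olefin (ring A) gives 2,6-cis.
5. Ring order: ring B (step 6), then ring A (step 17), polyene last.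

Key step: step 6

Remark: carotenoid numbering is used. Ring A is the prenyl-bearing ε-ring (C1–C6) and ring B the hydroxyprenyl-bearing ε-ring (C1'–C6'). In the target the C2 side chain and the C6 polyene are cis on ring A and trans on ring B.
Assumption: the D-fructose-derived Shi ketone delivers the (R)-epoxide of a 2-methylalk-2-ene (spiro transition-state model); if the facial sense proved opposite, the enantiomeric ketone would be used.
Assumption: (2E,4E,6E)-2,7-dimethylocta-2,4,6-trienedial (34) is purchased.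

**Ring B fragment**

Step 1
Reactants: 1 neryl acetate
Product: 2 [(2Z)-5-[(2R)-3,3-dimethyloxiran-2-yl]-3-methylpent-2-en-1-yl] acetate
Conditions: D-fructose-derived Shi ketone (1,2:4,5-di-O-isopropylidene-β-D-erythro-2,3-hexodiulo-2,6-pyranose, 0.3 equiv), KHSO5 (as 2KHSO5·KHSO4·K2SO4), K2CO3, Bu4NHSO4, Na2B4O7 buffer, CH3CN/CH2(OCH3)2, 0 °C
Reagents that add atoms: potassium peroxymonosulfate, [K+].[O-]S(=O)(=O)OO
Why: Shi asymmetric epoxidation: the chiral dioxirane should oxidise only the electron-rich 6,7-olefin (the 2,3-olefin is deactivated by the allylic acetate), and the spiro transition state should give the (R)-epoxide, the source of C2'.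

Step 2
Reactants: 2 epoxy acetate; 3 acetonitrile
Product: 5 (3R,6Z)-8-hydroxy-3-(2-hydroxypropan-2-yl)-6-methyloct-6-enenitrile, via epoxy alcohol lithium alkoxide 4 (not isolated)
Conditions: n-BuLi (5 equiv), CH3CN (5.5 equiv), THF, −78 °C; add 2; −78 °C to rt; aq. NH4Cl
Reagents that add atoms: acetonitrile (3), CC#N
Why: Excess lithioacetonitrile first removes the acetyl group (Claisen-type acyl transfer) and then opens the trisubstituted epoxide by SN2 attack at the secondary carbon with inversion, which fixes C2' and leaves the tertiary carbinol that later becomes the C1' cation.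

Step 3
Reactants: 5 hydroxy nitrile
Product: 7 (4R)-4-[(3Z)-5-hydroxy-3-methylpent-3-en-1-yl]-5,5-dimethyloxolan-2-ol (anomer mixture), via hydroxy aldehyde 6 (not isolated)
Conditions: i-Bu2AlH (4 equiv), CH2Cl2, −78 to −20 °C; aq. KNaC4H4O6, then pH 4 buffer
Reagents that add atoms: water, O
Why: Partial nitrile reduction by i-Bu2AlH to the aldimine and hydrolysis gives the γ-hydroxy aldehyde, which closes to the five-membered lactol (a temporary ring); the stereocentre is β to the carbonyl and cannot enolise.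

Step 4
Reactants: 7 lactol; 8 methyl 2-(triphenylphosphoranylidene)propanoate
Product: 9 methyl (2E,5R,8Z)-10-hydroxy-5-(2-hydroxypropan-2-yl)-2,8-dimethyldeca-2,8-dienoate
Conditions: 8 (1.5 equiv), toluene, 80 °C
Reagents that add atoms: methyl 2-(triphenylphosphoranylidene)propanoate (8), COC(=O)C(C)=P(c1ccccc1)(c1ccccc1)c1ccccc1
Why: Wittig olefination of the lactol, which reacts through the equilibrium share of its ring-opened hydroxy aldehyde tautomer, with the stabilised α-methyl ylide should give the (E)-trisubstituted enoate (the hydroxyprenyl chain at the ester oxidation level) and leaves the tertiary alcohol free.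

Step 5
Reactants: 9 diol ester
Product: 10 methyl (2E,5R,8Z)-10-(acetyloxy)-5-(2-hydroxypropan-2-yl)-2,8-dimethyldeca-2,8-dienoate
Conditions: Ac2O (1.1 equiv), pyridine, CH2Cl2, 0 °C
Reagents that add atoms: acetic anhydride, CC(=O)OC(C)=O
Why: Chemoselective acetylation of the primary allylic hydroxyl (the tertiary carbinol does not react under these conditions) restores the neryl acetate motif used for the cyclization.

Step 6
Reactants: 10 tertiary carbinol
Product: 11 methyl (2E)-4-[(1R,5S)-5-[(acetyloxy)methyl]-4,6,6-trimethylcyclohex-3-en-1-yl]-2-methylbut-2-enoate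
Conditions: SnCl4 (2.5 equiv), CH2Cl2, −78 to −40 °C; quench with Et3N/CH3OH at −78 °C
Reagents that add atoms: none
Why: SnCl4 ionises the tertiary carbinol to the C1' cation, which is captured by C6' of the (Z)-C5'=C6' olefin through a chair transition state, and the resulting C5' cation loses the axial C4' proton to give the C4'=C5' olefin. The closest known reaction type is the biomimetic cation–olefin cyclization of geranyl/neryl-type acetates and of pseudoionone to α-cyclogeranyl and α-ionone rings. Ring B closes in the 6-endo mode (both olefin carbons end up in the ring), C1'–C6' being the only bond formed. The new stereocentre C6' is controlled by the existing C2' centre together with the olefin geometry: the C2' side chain sits equatorial, anti to the forming bond, and the Z olefin forces C7' axial, so C2' and C6' should come out trans, i.e. (6'S) from (2'R). The step needs endocyclic proton loss and retention at C2'; the first rests on the axial C4'–H being the only ring C–H aligned with the empty orbital in this chair (the C6'–H is equatorial), the second on the C2'–H lying well off the cation p-axis in the folded conformer and on the low temperature. The enoate oxidation level and the acetate keep the side-chain olefin and the allylic oxygen from competing.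

Step 7
Reactants: 11 cyclized acetate
Product: 12 methyl (2E)-4-[(1R,5S)-5-(hydroxymethyl)-4,6,6-trimethylcyclohex-3-en-1-yl]-2-methylbut-2-enoate
Conditions: K2CO3 (cat.), CH3OH, rt
Reagents that add atoms: none
Why: Base-catalysed transesterification removes the acetate, while the conjugated methyl ester is unchanged in methanol.

Step 8
Reactants: 12 alcohol
Product: 13 methyl (2E)-4-[(1R,5S)-5-formyl-4,6,6-trimethylcyclohex-3-en-1-yl]-2-methylbut-2-enoate
Conditions: Dess–Martin periodinane, NaHCO3, CH2Cl2, 0 °C; used at once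
Reagents that add atoms: none
Why: Dess–Martin oxidation under buffered, non-basic conditions should give the β,γ-unsaturated aldehyde without enolisation at C6'.

Step 9
Reactants: 13 aldehyde; 14 dimethyl (2-oxopropyl)phosphonate
Product: 15 methyl (2E)-2-methyl-4-[(1R,5S)-4,6,6-trimethyl-5-[(1E)-3-oxobut-1-en-1-yl]cyclohex-3-en-1-yl]but-2-enoate
Conditions: 14, LiCl, i-Pr2NEt, CH3CN, rt
Reagents that add atoms: dimethyl (2-oxopropyl)phosphonate (14), COP(=O)(CC(C)=O)OC
Why: Horner–Wadsworth–Emmons olefination under Masamune–Roush conditions is mild enough for the epimerisable aldehyde and E-selective, giving the 2'-substituted α-ionone-type enone.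

Step 10
Reactants: 15 enone; 16 vinylmagnesium bromide
Product: 17 methyl (2E)-4-[(1R,5S)-5-[(1E)-3-hydroxy-3-methylpenta-1,4-dien-1-yl]-4,6,6-trimethylcyclohex-3-en-1-yl]-2-methylbut-2-enoate (carbinol epimers)
Conditions: 16 (1.2 equiv), THF, −78 °C; aq. NH4Cl
Reagents that add atoms: vinylmagnesium bromide (16), C=C[Mg]Br
Why: Grignard 1,2-addition to the methyl ketone, which is far more electrophilic than the α-methyl enoate at −78 °C; both carbinol epimers converge in the next step.

Step 11
Reactants: 17 vinyl carbinol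
Product: 18 [(2E,4E)-5-[(1S,5R)-5-[(2E)-4-methoxy-3-methyl-4-oxobut-2-en-1-yl]-2,6,6-trimethylcyclohex-2-en-1-yl]-3-methylpenta-2,4-dien-1-yl]triphenylphosphonium bromide
Conditions: PPh3·HBr, CH3OH, rt
Reagents that add atoms: triphenylphosphine hydrobromide, [Br-].c1ccc(cc1)[PH+](c1ccccc1)c1ccccc1
Why: Acid-mediated allylic transposition (SN1' through the pentadienyl cation) with capture by PPh3 at the primary terminus, the standard vinyl-ionol to Wittig-salt conversion; C6' is not part of the cation and should stay configured.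

**Ring A fragment**

Step 12
Reactants: 19 geranyl acetate
Product: 20 [(2E)-5-[(2R)-3,3-dimethyloxiran-2-yl]-3-methylpent-2-en-1-yl] acetate
Conditions: D-fructose-derived Shi ketone (1,2:4,5-di-O-isopropylidene-β-D-erythro-2,3-hexodiulo-2,6-pyranose, 0.3 equiv), KHSO5 (as 2KHSO5·KHSO4·K2SO4), K2CO3, Bu4NHSO4, Na2B4O7 buffer, CH3CN/CH2(OCH3)2, 0 °C
Reagents that add atoms: potassium peroxymonosulfate, [K+].[O-]S(=O)(=O)OO
Why: Shi asymmetric epoxidation of the 6,7-olefin with the same ketone should give the (R)-epoxide, the source of C2 (same spatial sense as C2').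

Step 13
Reactants: 20 epoxy acetate; 3 acetonitrile
Product: 22 (3R,6E)-8-hydroxy-3-(2-hydroxypropan-2-yl)-6-methyloct-6-enenitrile, via epoxy alcohol lithium alkoxide 21 (not isolated)
Conditions: n-BuLi (5 equiv), CH3CN (5.5 equiv), THF, −78 °C; add 20; −78 °C to rt; aq. NH4Cl
Reagents that add atoms: acetonitrile (3), CC#N
Why: Acetate removal followed by SN2 epoxide opening with inversion by lithioacetonitrile sets C2 and the tertiary carbinol.

Step 14
Reactants: 22 hydroxy nitrile
Product: 24 (4R)-4-[(3E)-5-hydroxy-3-methylpent-3-en-1-yl]-5,5-dimethyloxolan-2-ol (anomer mixture), via hydroxy aldehyde 23 (not isolated)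
Conditions: i-Bu2AlH (4 equiv), CH2Cl2, −78 to −20 °C; aq. KNaC4H4O6, then pH 4 buffer
Reagents that add atoms: water, O
Why: i-Bu2AlH reduction of the nitrile and hydrolysis give the γ-hydroxy aldehyde, which closes to the lactol.

Step 15
Reactants: 24 lactol; 25 isopropyltriphenylphosphonium iodide
Product: 26 (2E,6R)-6-(2-hydroxypropan-2-yl)-3,9-dimethyldeca-2,8-dien-1-ol
Conditions: 25 (3.5 equiv), n-BuLi (3.4 equiv), THF, 0 °C; then 24, 0 °C to rt
Reagents that add atoms: isopropyltriphenylphosphonium iodide (25), CC(C)[P+](c1ccccc1)(c1ccccc1)c1ccccc1.[I-]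
Why: Wittig olefination of the lactol, which reacts through its ring-opened hydroxy aldehyde tautomer, with the non-stabilised isopropylidene ylide (excess ylide also deprotonates the hydroxyls) installs the prenyl group directly; no olefin geometry is at stake.

Step 16
Reactants: 26 diol
Product: 27 (2E,6R)-6-(2-hydroxypropan-2-yl)-3,9-dimethyldeca-2,8-dien-1-yl acetate
Conditions: Ac2O (1.1 equiv), pyridine, CH2Cl2, 0 °C
Reagents that add atoms: acetic anhydride, CC(=O)OC(C)=O
Why: Chemoselective acetylation of the primary allylic hydroxyl over the tertiary carbinol.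

Step 17
Reactants: 27 tertiary carbinol
Product: 28 [(1R,5S)-2,6,6-trimethyl-5-(3-methylbut-2-en-1-yl)cyclohex-2-en-1-yl]methyl acetate
Conditions: SnCl4 (2.5 equiv), CH2Cl2, −78 °C; quench with Et3N/CH3OH at −78 °C
Reagents that add atoms: none
Why: The same tertiary-cation/olefin cyclization as step 6 (6-endo, chair), but the (E)-olefin places C7 equatorial beside the equatorial C2 side chain, so ring A should form 2,6-cis; proton loss from C4 rather than from C6 should be favoured by the inductive effect of the acetoxymethyl group, and the low temperature and aprotic Lewis acid are meant to leave the prenyl olefin untouched.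

Step 18
Reactants: 28 cyclized acetate
Product: 29 [(1R,5S)-2,6,6-trimethyl-5-(3-methylbut-2-en-1-yl)cyclohex-2-en-1-yl]methanol
Conditions: K2CO3 (cat.), CH3OH, rt
Reagents that add atoms: none
Why: Base-catalysed transesterification removes the acetate.

Step 19
Reactants: 29 alcohol
Product: 30 (1R,5S)-2,6,6-trimethyl-5-(3-methylbut-2-en-1-yl)cyclohex-2-ene-1-carbaldehyde
Conditions: Dess–Martin periodinane, NaHCO3, CH2Cl2, 0 °C; used at once
Reagents that add atoms: none
Why: Buffered Dess–Martin oxidation should give the aldehyde without enolisation at C6.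

Step 20
Reactants: 30 aldehyde; 14 dimethyl (2-oxopropyl)phosphonate
Product: 31 (3E)-4-[(1R,5S)-2,6,6-trimethyl-5-(3-methylbut-2-en-1-yl)cyclohex-2-en-1-yl]but-3-en-2-one
Conditions: 14, LiCl, i-Pr2NEt, CH3CN, rt
Reagents that add atoms: dimethyl (2-oxopropyl)phosphonate (14), COP(=O)(CC(C)=O)OC
Why: Horner–Wadsworth–Emmons olefination under Masamune–Roush conditions, E-selective and mild toward the epimerisable aldehyde.

Step 21
Reactants: 31 enone; 16 vinylmagnesium bromide
Product: 32 (1E)-3-methyl-1-[(1R,5S)-2,6,6-trimethyl-5-(3-methylbut-2-en-1-yl)cyclohex-2-en-1-yl]penta-1,4-dien-3-ol (carbinol epimers)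
Conditions: 16 (1.2 equiv), THF, −78 °C; aq. NH4Cl
Reagents that add atoms: vinylmagnesium bromide (16), C=C[Mg]Br
Why: Grignard 1,2-addition to the methyl ketone; the new carbinol centre is lost in the next step.

Step 22
Reactants: 32 vinyl carbinol
Product: 33 [(2E,4E)-3-methyl-5-[(1R,5S)-2,6,6-trimethyl-5-(3-methylbut-2-en-1-yl)cyclohex-2-en-1-yl]penta-2,4-dien-1-yl]triphenylphosphonium bromide
Conditions: PPh3·HBr, CH3OH, rt
Reagents that add atoms: triphenylphosphine hydrobromide, [Br-].c1ccc(cc1)[PH+](c1ccccc1)c1ccccc1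
Why: SN1'-type allylic transposition with capture by PPh3 at the primary terminus, as in step 11.

**Assembly**

Step 23
Reactants: 33 ring A phosphonium salt; 34 (2E,4E,6E)-2,7-dimethylocta-2,4,6-trienedial
Product: 36 (2E,4E,6E,8E,10E,12E)-2,7,11-trimethyl-13-[(1R,5S)-2,6,6-trimethyl-5-(3-methylbut-2-en-1-yl)cyclohex-2-en-1-yl]trideca-2,4,6,8,10,12-hexaenal, via phosphorus ylide 35 (not isolated)
Conditions: NaOCH3, CH3OH/CH2Cl2, 0 °C to rt, 34 (3 equiv); then reflux in n-heptane (Z to E)
Reagents that add atoms: (2E,4E,6E)-2,7-dimethylocta-2,4,6-trienedial (34), O=C/C(C)=C/C=C/C=C(C)/C=O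
Why: Wittig reaction of the ylide with an excess of the symmetrical dialdehyde should favour mono-olefination at C11=C12, and Z isomers at the new bond are equilibrated thermally to E.

Step 24
Reactants: 18 ring B phosphonium salt; 36 C30 aldehyde
Product: 38 methyl ester of the target (CO2CH3 in place of CH2OH on the ring B side chain; 2S,6R,2'R,6'S; all-E), via phosphorus ylide 37 (not isolated)
Conditions: NaOCH3, CH3OH/CH2Cl2, rt; then reflux in n-heptane (Z to E)
Reagents that add atoms: none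
Why: The second Wittig reaction forms C11'=C12' and joins ring B; thermal equilibration should give the all-E polyene, and NaOCH3 in CH3OH cannot scramble the methyl ester.

Step 25
Reactants: 38 C50 methyl ester
Product: 39 (2S,6R,2'R,6'S)-2'-[(2E)-4-hydroxy-3-methylbut-2-en-1-yl]-2-(3-methylbut-2-en-1-yl)-ε,ε-carotene (target)
Conditions: i-Bu2AlH (2.5 equiv), CH2Cl2, −78 °C; aq. KNaC4H4O6
Reagents that add atoms: none
Why: i-Bu2AlH 1,2-reduction of the α,β-unsaturated methyl ester to the (E)-allylic alcohol at −78 °C, leaving the polyene and the four stereocentres untouched.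

**Compound list**

1 | neryl acetate, (2Z)-3,7-dimethylocta-2,6-dien-1-yl acetate | CC(C)=CCC/C(C)=C\COC(C)=O | starting material
2 | [(2Z)-5-[(2R)-3,3-dimethyloxiran-2-yl]-3-methylpent-2-en-1-yl] acetate | CC(=O)OC/C=C(C)\CC[C@H]1OC1(C)C | intermediate
3 | acetonitrile | CC#N | starting material
4 | (2Z)-5-[(2R)-3,3-dimethyloxiran-2-yl]-3-methylpent-2-en-1-ol (formed as its lithium alkoxide) | OC/C=C(C)\CC[C@H]1OC1(C)C | intermediate
5 | (3R,6Z)-8-hydroxy-3-(2-hydroxypropan-2-yl)-6-methyloct-6-enenitrile | OC/C=C(C)\CC[C@H](CC#N)C(C)(C)O | intermediate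
6 | (3R,6Z)-8-hydroxy-3-(2-hydroxypropan-2-yl)-6-methyloct-6-enal | OC/C=C(C)\CC[C@H](CC=O)C(C)(C)O | intermediate
7 | (4R)-4-[(3Z)-5-hydroxy-3-methylpent-3-en-1-yl]-5,5-dimethyloxolan-2-ol | OC/C=C(C)\CC[C@H](CC1O)C(C)(C)O1 | intermediate
8 | methyl 2-(triphenylphosphoranylidene)propanoate | COC(=O)C(C)=P(c1ccccc1)(c1ccccc1)c1ccccc1 | starting material
9 | methyl (2E,5R,8Z)-10-hydroxy-5-(2-hydroxypropan-2-yl)-2,8-dimethyldeca-2,8-dienoate | OC/C=C(C)\CC[C@H](C/C=C(\C)C(=O)OC)C(C)(C)O | intermediate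
10 | methyl (2E,5R,8Z)-10-(acetyloxy)-5-(2-hydroxypropan-2-yl)-2,8-dimethyldeca-2,8-dienoate | CC(=O)OC/C=C(C)\CC[C@H](C/C=C(\C)C(=O)OC)C(C)(C)O | intermediate
11 | methyl (2E)-4-[(1R,5S)-5-[(acetyloxy)methyl]-4,6,6-trimethylcyclohex-3-en-1-yl]-2-methylbut-2-enoate | CC(=O)OC[C@H]1C(C)=CC[C@H](C/C=C(\C)C(=O)OC)C1(C)C | intermediate
12 | methyl (2E)-4-[(1R,5S)-5-(hydroxymethyl)-4,6,6-trimethylcyclohex-3-en-1-yl]-2-methylbut-2-enoate | OC[C@H]1C(C)=CC[C@H](C/C=C(\C)C(=O)OC)C1(C)C | intermediate
13 | methyl (2E)-4-[(1R,5S)-5-formyl-4,6,6-trimethylcyclohex-3-en-1-yl]-2-methylbut-2-enoate | O=C[C@H]1C(C)=CC[C@H](C/C=C(\C)C(=O)OC)C1(C)C | intermediate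
14 | dimethyl (2-oxopropyl)phosphonate | COP(=O)(CC(C)=O)OC | starting material
15 | methyl (2E)-2-methyl-4-[(1R,5S)-4,6,6-trimethyl-5-[(1E)-3-oxobut-1-en-1-yl]cyclohex-3-en-1-yl]but-2-enoate | CC(=O)/C=C/[C@H]1C(C)=CC[C@H](C/C=C(\C)C(=O)OC)C1(C)C | intermediate
16 | vinylmagnesium bromide | C=C[Mg]Br | starting material
17 | methyl (2E)-4-[(1R,5S)-5-[(1E)-3-hydroxy-3-methylpenta-1,4-dien-1-yl]-4,6,6-trimethylcyclohex-3-en-1-yl]-2-methylbut-2-enoate | C=CC(C)(O)/C=C/[C@H]1C(C)=CC[C@H](C/C=C(\C)C(=O)OC)C1(C)C | intermediate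
18 | [(2E,4E)-5-[(1S,5R)-5-[(2E)-4-methoxy-3-methyl-4-oxobut-2-en-1-yl]-2,6,6-trimethylcyclohex-2-en-1-yl]-3-methylpenta-2,4-dien-1-yl]triphenylphosphonium bromide | [Br-].c1ccc(cc1)[P+](c1ccccc1)(c1ccccc1)C/C=C(C)/C=C/[C@H]1C(C)=CC[C@H](C/C=C(\C)C(=O)OC)C1(C)C | intermediate
19 | geranyl acetate, (2E)-3,7-dimethylocta-2,6-dien-1-yl acetate | CC(C)=CCC/C(C)=C/COC(C)=O | starting material
20 | [(2E)-5-[(2R)-3,3-dimethyloxiran-2-yl]-3-methylpent-2-en-1-yl] acetate | CC(=O)OC/C=C(C)/CC[C@H]1OC1(C)C | intermediate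
21 | (2E)-5-[(2R)-3,3-dimethyloxiran-2-yl]-3-methylpent-2-en-1-ol (formed as its lithium alkoxide) | OC/C=C(C)/CC[C@H]1OC1(C)C | intermediate
22 | (3R,6E)-8-hydroxy-3-(2-hydroxypropan-2-yl)-6-methyloct-6-enenitrile | OC/C=C(C)/CC[C@H](CC#N)C(C)(C)O | intermediate
23 | (3R,6E)-8-hydroxy-3-(2-hydroxypropan-2-yl)-6-methyloct-6-enal | OC/C=C(C)/CC[C@H](CC=O)C(C)(C)O | intermediate
24 | (4R)-4-[(3E)-5-hydroxy-3-methylpent-3-en-1-yl]-5,5-dimethyloxolan-2-ol | OC/C=C(C)/CC[C@H](CC1O)C(C)(C)O1 | intermediate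
25 | isopropyltriphenylphosphonium iodide | CC(C)[P+](c1ccccc1)(c1ccccc1)c1ccccc1.[I-] | starting material
26 | (2E,6R)-6-(2-hydroxypropan-2-yl)-3,9-dimethyldeca-2,8-dien-1-ol | OC/C=C(C)/CC[C@H](CC=C(C)C)C(C)(C)O | intermediate
27 | (2E,6R)-6-(2-hydroxypropan-2-yl)-3,9-dimethyldeca-2,8-dien-1-yl acetate | CC(=O)OC/C=C(C)/CC[C@H](CC=C(C)C)C(C)(C)O | intermediate
28 | [(1R,5S)-2,6,6-trimethyl-5-(3-methylbut-2-en-1-yl)cyclohex-2-en-1-yl]methyl acetate | CC(=O)OC[C@@H]1C(C)=CC[C@H](CC=C(C)C)C1(C)C | intermediate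
29 | [(1R,5S)-2,6,6-trimethyl-5-(3-methylbut-2-en-1-yl)cyclohex-2-en-1-yl]methanol | OC[C@@H]1C(C)=CC[C@H](CC=C(C)C)C1(C)C | intermediate
30 | (1R,5S)-2,6,6-trimethyl-5-(3-methylbut-2-en-1-yl)cyclohex-2-ene-1-carbaldehyde | O=C[C@@H]1C(C)=CC[C@H](CC=C(C)C)C1(C)C | intermediate
31 | (3E)-4-[(1R,5S)-2,6,6-trimethyl-5-(3-methylbut-2-en-1-yl)cyclohex-2-en-1-yl]but-3-en-2-one | CC(=O)/C=C/[C@@H]1C(C)=CC[C@H](CC=C(C)C)C1(C)C | intermediate
32 | (1E)-3-methyl-1-[(1R,5S)-2,6,6-trimethyl-5-(3-methylbut-2-en-1-yl)cyclohex-2-en-1-yl]penta-1,4-dien-3-ol | C=CC(C)(O)/C=C/[C@@H]1C(C)=CC[C@H](CC=C(C)C)C1(C)C | intermediate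
33 | [(2E,4E)-3-methyl-5-[(1R,5S)-2,6,6-trimethyl-5-(3-methylbut-2-en-1-yl)cyclohex-2-en-1-yl]penta-2,4-dien-1-yl]triphenylphosphonium bromide | [Br-].c1ccc(cc1)[P+](c1ccccc1)(c1ccccc1)C/C=C(C)/C=C/[C@@H]1C(C)=CC[C@H](CC=C(C)C)C1(C)C | intermediate
34 | (2E,4E,6E)-2,7-dimethylocta-2,4,6-trienedial | O=C/C(C)=C/C=C/C=C(C)/C=O | starting material
35 | phosphorus ylide of 33 | c1ccc(cc1)P(c1ccccc1)(c1ccccc1)=C/C=C(C)/C=C/[C@@H]1C(C)=CC[C@H](CC=C(C)C)C1(C)C | intermediate
36 | (2E,4E,6E,8E,10E,12E)-2,7,11-trimethyl-13-[(1R,5S)-2,6,6-trimethyl-5-(3-methylbut-2-en-1-yl)cyclohex-2-en-1-yl]trideca-2,4,6,8,10,12-hexaenal | CC(C)=CC[C@H]1CC=C(C)[C@@H](/C=C/C(C)=C/C=C/C(C)=C/C=C/C=C(C)/C=O)C1(C)C | intermediate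
37 | phosphorus ylide of 18 | c1ccc(cc1)P(c1ccccc1)(c1ccccc1)=C/C=C(C)/C=C/[C@H]1C(C)=CC[C@H](C/C=C(\C)C(=O)OC)C1(C)C | intermediate
38 | methyl (2E)-2-methyl-4-{(1R,5S)-4,6,6-trimethyl-5-[(1E,3E,5E,7E,9E,11E,13E,15E,17E)-3,7,12,16-tetramethyl-18-[(1R,5S)-2,6,6-trimethyl-5-(3-methylbut-2-en-1-yl)cyclohex-2-en-1-yl]octadeca-1,3,5,7,9,11,13,15,17-nonaen-1-yl]cyclohex-3-en-1-yl}but-2-enoate | CC(C)=CC[C@H]1CC=C(C)[C@@H](/C=C/C(C)=C/C=C/C(C)=C/C=C/C=C(C)/C=C/C=C(C)/C=C/[C@H]2C(C)=CC[C@H](C/C=C(\C)C(=O)OC)C2(C)C)C1(C)C | intermediate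
39 | (2S,6R,2'R,6'S)-2'-[(2E)-4-hydroxy-3-methylbut-2-en-1-yl]-2-(3-methylbut-2-en-1-yl)-ε,ε-carotene | CC(C)=CC[C@H]1CC=C(C)[C@@H](/C=C/C(C)=C/C=C/C(C)=C/C=C/C=C(C)/C=C/C=C(C)/C=C/[C@H]2C(C)=CC[C@H](C/C=C(\C)CO)C2(C)C)C1(C)C | target

**Step count and risks**

Total steps: 25. Longest linear sequence: 14 (steps 12–22, then 23, 24, 25).

Steps most likely to fail:

Step 6 (key cyclization). What may go wrong: unselective proton loss from the C5' cation (exocyclic or tetrasubstituted olefin isomers), leakage through a boat that lowers the trans selectivity, and erosion of C2' by reversible proton loss or 1,2-hydride shift in the open tertiary cation. The fallback answers the first two and sets out from diol ester 9. MnO2 oxidation of the allylic alcohol should give methyl (2E,5R,8Z)-5-(2-hydroxypropan-2-yl)-2,8-dimethyl-10-oxodeca-2,8-dienoate F1. Horner–Wadsworth–Emmons reaction with 14 should give the pseudoionone-type dienone methyl (2E,5R,8Z,10E)-5-(2-hydroxypropan-2-yl)-2,8-dimethyl-12-oxotrideca-2,8,10-trienoate F2. Treatment with 85% H3PO4 (the classical pseudoionone to α-ionone cyclization, which ends with endocyclic proton loss) closes the same C1'–C6' bond and should give enone 15 together with its C6' epimer. Because the C6' proton of this enone is the exchangeable γ-proton, brief NaOCH3/CH3OH equilibration is expected to converge on the 2',6'-trans isomer, which should be the more stable one (C6' substituent pseudo-axial, away from the C1' and C5' methyls). The route is rejoined at 15.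

Step 2 (epoxide opening). What may go wrong: SN2 attack at the hindered secondary epoxide carbon is slow, so self-condensation of the nitrile anion and base-induced isomerization of the epoxide to an allylic alcohol take over. The fallback sets out from 2. K2CO3 in CH3OH gives epoxy alcohol 4, isolated here. Lithium acetylide–ethylenediamine complex in DMSO, a small and thermally robust nucleophile known to open trisubstituted epoxides at the less substituted carbon with inversion, should give (2Z,6R)-6-ethynyl-3,7-dimethyloct-2-ene-1,7-diol F3. Anti-Markovnikov hydroboration of the terminal alkyne with dicyclohexylborane and NaBO3 oxidation should give aldehyde 6 and hence lactol 7, where the route is rejoined.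

Step 9 (olefination of the aldehyde). What may go wrong: enolization of the β,γ-unsaturated aldehyde during olefination, with epimerization at C6' or migration of the ring olefin into conjugation. The fallback avoids the aldehyde and sets out from alcohol 12. A Mitsunobu reaction with 1-phenyl-1H-tetrazole-5-thiol should give methyl (2E)-2-methyl-4-[(1R,5S)-4,6,6-trimethyl-5-{[(1-phenyl-1H-tetrazol-5-yl)sulfanyl]methyl}cyclohex-3-en-1-yl]but-2-enoate F4. Oxidation with (NH4)6Mo7O24/H2O2 should give the corresponding sulfone methyl (2E)-2-methyl-4-[(1R,5S)-4,6,6-trimethyl-5-{[(1-phenyl-1H-tetrazol-5-yl)sulfonyl]methyl}cyclohex-3-en-1-yl]but-2-enoate F5. Julia–Kocienski olefination (KN(SiMe3)2, DME, −60 °C) with commercial (2E)-4-(acetyloxy)-2-methylbut-2-enal builds C7'=C8' and brings in C8'–C11' in one step, giving methyl (2E)-4-[(1R,5S)-5-[(1E,3E)-5-(acetyloxy)-3-methylpenta-1,3-dien-1-yl]-4,6,6-trimethylcyclohex-3-en-1-yl]-2-methylbut-2-enoate F6. K2CO3 in CH3OH should give methyl (2E)-4-[(1R,5S)-5-[(1E,3E)-5-hydroxy-3-methylpenta-1,3-dien-1-yl]-4,6,6-trimethylcyclohex-3-en-1-yl]-2-methylbut-2-enoate F7. PPh3·HBr converts F7 into phosphonium salt 18, where the route is rejoined; steps 8 to 10 are bypassed.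

**Further compounds**

F1 | step 6 | methyl (2E,5R,8Z)-5-(2-hydroxypropan-2-yl)-2,8-dimethyl-10-oxodeca-2,8-dienoate | O=C/C=C(C)\CC[C@H](C/C=C(\C)C(=O)OC)C(C)(C)O
F2 | step 6 | methyl (2E,5R,8Z,10E)-5-(2-hydroxypropan-2-yl)-2,8-dimethyl-12-oxotrideca-2,8,10-trienoate | CC(=O)/C=C/C=C(C)\CC[C@H](C/C=C(\C)C(=O)OC)C(C)(C)O
F3 | step 2 | (2Z,6R)-6-ethynyl-3,7-dimethyloct-2-ene-1,7-diol | OC/C=C(C)\CC[C@H](C#C)C(C)(C)O
F4 | step 9 | methyl (2E)-2-methyl-4-[(1R,5S)-4,6,6-trimethyl-5-{[(1-phenyl-1H-tetrazol-5-yl)sulfanyl]methyl}cyclohex-3-en-1-yl]but-2-enoate | c1ccc(cc1)-n1nnnc1SC[C@H]1C(C)=CC[C@H](C/C=C(\C)C(=O)OC)C1(C)C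
F5 | step 9 | methyl (2E)-2-methyl-4-[(1R,5S)-4,6,6-trimethyl-5-{[(1-phenyl-1H-tetrazol-5-yl)sulfonyl]methyl}cyclohex-3-en-1-yl]but-2-enoate | c1ccc(cc1)-n1nnnc1S(=O)(=O)C[C@H]1C(C)=CC[C@H](C/C=C(\C)C(=O)OC)C1(C)C
F6 | step 9 | methyl (2E)-4-[(1R,5S)-5-[(1E,3E)-5-(acetyloxy)-3-methylpenta-1,3-dien-1-yl]-4,6,6-trimethylcyclohex-3-en-1-yl]-2-methylbut-2-enoate | CC(=O)OC/C=C(C)/C=C/[C@H]1C(C)=CC[C@H](C/C=C(\C)C(=O)OC)C1(C)C
F7 | step 9 | methyl (2E)-4-[(1R,5S)-5-[(1E,3E)-5-hydroxy-3-methylpenta-1,3-dien-1-yl]-4,6,6-trimethylcyclohex-3-en-1-yl]-2-methylbut-2-enoate | OC/C=C(C)/C=C/[C@H]1C(C)=CC[C@H](C/C=C(\C)C(=O)OC)C1(C)C
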